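## Retrosynthetic overview

1. The three angelates go on last. The cis-8,9-diol comes from dihydroxylation of a C8=C9 alkene anti to C7–OH, and that allylic alcohol from a Wharton transposition of a 7,8-epoxy-9-ketone.
2. Key disconnection: the cyclobutane bond C10–C11. It joins the two α-carbons of a C1/C9 diketone (C10 enolate plus a C11 α-iodo ketone made in the flask as enolonium equivalent), which reveals a cis-fused bicyclo[5.4.0]undecene-dione.
3. The seven-membered ring comes from a CH–CH3 ring enlargement of a cis-octalenone, the enantioselective Diels–Alder adduct of 4,4-dimethylcyclohexa-2,5-dienone and a 2-silyloxypenta-1,3-diene.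
4. Ring order: ring B (bought as the dienone) → ring A by Diels–Alder → ring B enlarged from six to seven → cyclobutane last, which completes both bridged ring systems at once.

Conventions: carbons carry the longipinane labels of the target in every intermediate. C1 is the ketone, C2=C3 the enone alkene (CH3 on C3), C6 is CMe2, C7–C9 are the oxygenated carbons, C10 is the methyl-bearing quaternary carbon, and C4, C5, C11 are the cyclobutane CH groups. Ring A = C1–C2–C3–C4–C5–C11; ring B = the ring holding C6–C9.

Assumption: 4,4-dimethylcyclohexa-2,5-dien-1-one is bought as a catalogue compound.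

Assumption: the (S)-oxazaborolidinium catalyst is taken to give the enantiomer drawn (α-C–H···O binding model for cyclic enones); the (R)-catalyst is used if the sense is opposite.

## Route

Step 1
Reactants: 1 (E)-pent-3-en-2-one
Product: 2 (E)-2-(tert-butyldimethylsilyloxy)penta-1,3-diene
Conditions: TBSOTf, Et3N, Et2O, 0 °C
Reagents that add atoms: tert-butyldimethylsilyl trifluoromethanesulfonate, CC(C)(C)[Si](C)(C)OS(=O)(=O)C(F)(F)F
Why: Silyl enol ether formation by soft enolisation: an acetyl proton is removed and the cross-conjugated enolate is trapped on oxygen, leaving the (E)-propenyl unit unchanged.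

Step 2
Reactants: 2 (E)-2-(tert-butyldimethylsilyloxy)penta-1,3-diene; 3 4,4-dimethylcyclohexa-2,5-dien-1-one
Product: 4 cis-fused octalenone silyl enol ether (ring A: C11H2–C1(OTBS)=C2H–C3H(CH3)–C4H–C5H; ring B: C4–C9(=O)–C8H=C7H–C6(CH3)2–C5)
Conditions: (S)-1-(2-methylphenyl)-3,3-diphenyltetrahydro-1H,3H-pyrrolo[1,2-c][1,3,2]oxazaborole (20 mol %), HN(SO2CF3)2 (17 mol %), CH2Cl2, −78 → −20 °C
Reagents that add atoms: none
Why: Enantioselective Diels–Alder reaction under chiral oxazaborolidinium catalysis: the CH2 terminus (C11) bonds to the β-carbon (C5) and the methyl-bearing terminus (C3) to the α-carbon (C4) by the ortho/para rule, suprafacial addition makes the C4–H/C5–H fusion cis, endo approach puts C3–CH3 cis to C9, and the catalyst selects one enantiotopic π-face of the achiral dienone to fix C4 and C5 absolutely.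

Step 3
Reactants: 4 cis-fused octalenone silyl enol ether
Product: 5 ring-enlarged cis-fused bicyclic enone (ring B: C4–C10H(CH3)–C9(=O)–C8H=C7H–C6(CH3)2–C5; C10 epimer mixture)
Conditions: CH3CHN2 (Et2O solution, 1.5 equiv), Sc(OTf)3 (10 mol %), toluene/CH2Cl2, −78 °C
Reagents that add atoms: diazoethane, CC=[N+]=[N-]
Why: Lewis-acid-catalysed diazoalkane carbonyl homologation (Tiffeneau–Demjanov-type carbon insertion): diazoethane adds to the activated C9 carbonyl and the sp3 ring-fusion carbon C4 migrates with retention (the alkenyl carbon C8 migrates poorly), inserting C10H(CH3) between C4 and C9; the C10 configuration is irrelevant because C10 is enolised in step 6.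

Step 4
Reactants: 5 ring-enlarged cis-fused bicyclic enone
Product: 6 7,8-epoxy-9-ketone silyl enol ether (epoxide oxygen on the ring B face anti to ring A)
Conditions: t-BuOOH (decane solution), 1,8-diazabicyclo[5.4.0]undec-7-ene (1.2 equiv), CH2Cl2, 0 °C → rt
Reagents that add atoms: tert-butyl hydroperoxide, CC(C)(C)OO
Why: Weitz–Scheffer nucleophilic epoxidation: only the ring B enone is an acceptor (ring A is masked as a silyl enol ether) and the hydroperoxide adds to C7 from the convex face of the cis-fused bicycle, anti to ring A, which sets C7 relative to C4/C5.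

Step 5
Reactants: 6 7,8-epoxy-9-ketone silyl enol ether
Product: 7 cis-fused epoxy enedione (C1(=O)–C2H=C3(CH3) enone in ring A; 7,8-epoxy-9-ketone in ring B)
Conditions: Pd(OAc)2 (1.1 equiv), MeCN, 40 °C
Reagents that add atoms: none
Why: Saegusa–Ito oxidation: the palladium enolate bound at C2 undergoes β-hydride elimination from C3–H, which unmasks the C1 enone regiospecifically and erases the C3 stereocentre.

Step 6
Reactants: 7 cis-fused epoxy enedione
Product: 10 7,8-epoxylongipin-2-ene-1,9-dione (tricyclic), via dilithium bis-enolate 8 (not isolated), via α′-iodo ketone lithium enolate 9 (not isolated)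
Conditions: 7 added to LiN(iPr)2 (2.3 equiv), THF, −78 °C; then I2 (1.0 equiv), −78 → −20 °C
Reagents that add atoms: none
Why: Proposed new method: double deprotonation gives the C11 enolate (kinetic α′ site of the enone) and the C10 enolate (only enolisable site of the epoxy ketone); iodine iodinates C11 on the face anti to C6, and the C10 enolate, held gauche to C11 by the cis ring fusion, displaces iodide with inversion (4-exo-tet), so two normally nucleophilic α-carbons are joined with the α-iodo ketone as enolonium partner; the tether forces C10–C11 to form on the ring A face and so fixes C10 and C11, iodine transfer between enolates corrects a first iodination at C10, and O-alkylation would give an anti-Bredt enol ether; closest known reaction types are the iodine- or CuCl2-mediated intramolecular oxidative coupling of bis-enolates to three- and four-membered rings and the intramolecular ester-enolate alkylation that closes bicyclo[3.1.1]heptanes.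

Step 7
Reactants: 10 7,8-epoxylongipin-2-ene-1,9-dione
Product: 12 7-hydroxylongipina-2,8-dien-1-one, via C9 hydrazone 11 (not isolated)
Conditions: N2H4·H2O (3 equiv), CH3CO2H (cat.), MeOH, 0 °C → rt
Reagents that add atoms: none
Why: Wharton transposition: the epoxy hydrazone opens at C8–O and loses N2 to give the C8=C9 alkene and the C7 alcohol with the C7–O bond untouched (configuration retained); the hindered, β,β-disubstituted C1 enone should condense with hydrazine much more slowly than the α,β-epoxy ketone.

Step 8
Reactants: 12 7-hydroxylongipina-2,8-dien-1-one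
Product: 13 7,8,9-trihydroxylongipin-2-en-1-one (8-OH and 9-OH cis to each other and trans to 7-OH)
Conditions: OsO4 (5 mol %), N-methylmorpholine N-oxide (2 equiv), acetone/H2O 4:1, rt
Reagents that add atoms: osmium tetroxide, O=[Os](=O)(=O)=O; N-methylmorpholine N-oxide, C[N+]1([O-])CCOCC1; water, O
Why: Upjohn dihydroxylation: OsO4 adds suprafacially to the cis C8=C9 alkene (the enone alkene is electron-poor and trisubstituted) on the face anti to the allylic C7–OH (Kishi's empirical rule), which sets C8 and C9.

Step 9
Reactants: 13 7,8,9-trihydroxylongipin-2-en-1-one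
Product: 14 CNP0330079.1, (4R,5S,7S,8R,9S,10R,11R)-7,8,9-tris[(Z)-2-methylbut-2-enoyloxy]longipin-2-en-1-one
Conditions: (Z)-2-methylbut-2-enoic anhydride (6 equiv), Cs2CO3 (6 equiv), MeCN, 25 → 45 °C
Reagents that add atoms: angelic anhydride [(Z)-2-methylbut-2-enoic anhydride], C/C=C(/C)C(=O)OC(=O)/C(C)=C\C
Why: Base-mediated O-acylation with the preformed (Z)-anhydride: no nucleophilic amine catalyst is present, so the angelate is not isomerised to tiglate by addition–elimination, and no stereocentre is touched.

## Compound list

1 | (E)-pent-3-en-2-one | C/C=C/C(C)=O | starting material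
2 | (E)-2-(tert-butyldimethylsilyloxy)penta-1,3-diene | C=C(O[Si](C)(C)C(C)(C)C)/C=C/C | intermediate
3 | 4,4-dimethylcyclohexa-2,5-dien-1-one | CC1(C)C=CC(=O)C=C1 | starting material
4 | 6-(tert-butyldimethylsilyloxy)-4,4,8-trimethyl-4a,5,8,8a-tetrahydronaphthalen-1(4H)-one; ring-fusion hydrogens cis, 8-CH3 cis to the carbonyl carbon on ring A (endo adduct) | C1=CC(C)(C)[C@@H]2CC(O[Si](C)(C)C(C)(C)C)=C[C@H](C)[C@@H]2C1=O | intermediate
5 | 3-(tert-butyldimethylsilyloxy)-1,5,5,9-tetramethyl-1,4,4a,5,9,9a-hexahydro-8H-benzo[7]annulen-8-one; cis-fused, C10 (annulene C9) epimer mixture left unspecified | C1=CC(C)(C)[C@@H]2CC(O[Si](C)(C)C(C)(C)C)=C[C@H](C)[C@@H]2C(C)C1=O | intermediate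
6 | 7,8-epoxide of 5 (longipinane labels); epoxide oxygen anti to ring A, C10 epimer mixture | [C@H]12O[C@H]1C(C)(C)[C@@H]3CC(O[Si](C)(C)C(C)(C)C)=C[C@H](C)[C@@H]3C(C)C2=O | intermediate
7 | cis-fused bicyclic epoxy enedione: ring A C1(=O)–C2H=C3(CH3) enone, ring B 7,8-epoxy-9-ketone with C10H(CH3), C10 epimer mixture | [C@H]12O[C@H]1C(C)(C)[C@@H]3CC(=O)C=C(C)[C@@H]3C(C)C2=O | intermediate
8 | dilithium bis-enolate of 7 (C11=C1–OLi and C10=C9–OLi) | [Li+].[Li+].[C@H]12O[C@H]1C(C)(C)[C@@H]3C=C([O-])C=C(C)[C@@H]3C(C)=C2[O-] | intermediate (not isolated)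
9 | C11 α′-iodo ketone carrying the C10=C9–OLi enolate; iodine trans to C10 and C6 on ring A | [Li+].[C@H]12O[C@H]1C(C)(C)[C@@H]3[C@@H](I)C(=O)C=C(C)[C@@H]3C(C)=C2[O-] | intermediate (not isolated)
10 | 7,8-epoxylongipin-2-ene-1,9-dione; epoxide on the face away from C11, configuration at C4, C5, C10, C11 as in the target | [C@H]12O[C@H]1C(C)(C)[C@@H]3[C@H]4C(=O)C=C(C)[C@@H]3[C@@]4(C)C2=O | intermediate
11 | C9 hydrazone of 10 | [C@H]12O[C@H]1C(C)(C)[C@@H]3[C@H]4C(=O)C=C(C)[C@@H]3[C@@]4(C)C2=NN | intermediate (not isolated)
12 | 7-hydroxylongipina-2,8-dien-1-one; C7 configured as in the target | C1=C[C@@H](O)C(C)(C)[C@@H]2[C@H]3C(=O)C=C(C)[C@@H]2[C@]31C | intermediate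
13 | 7,8,9-trihydroxylongipin-2-en-1-one; 8-OH cis to 9-OH, 7-OH trans to 8-OH | O[C@@H]1[C@@H](O)C(C)(C)[C@@H]2[C@H]3C(=O)C=C(C)[C@@H]2[C@@]3(C)[C@@H]1O | intermediate
14 | CNP0330079.1, (4R,5S,7S,8R,9S,10R,11R)-7,8,9-tris(angeloyloxy)longipin-2-en-1-one | C/C=C(/C)C(=O)O[C@@H]1[C@@H](OC(=O)/C(C)=C\C)C(C)(C)[C@@H]2[C@H]3C(=O)C=C(C)[C@@H]2[C@@]3(C)[C@@H]1OC(=O)/C(C)=C\C | target

## Step count and risks

Total step count: 9. Longest linear sequence: 9 steps (1 → 14; 8 steps from 3).

Three steps most likely to fail:

Step 6 (cyclobutane closure). The mono-enolate can undergo intramolecular aldol addition, the α′-iodo ketone can lose HI towards a phenol, and lithium iodide can attack the epoxide. The fallback sets out from 7: double deprotonation with LiN(iPr)2 and O-silylation with Me3SiCl gives the bis(trimethylsilyl enol ether) F1 (C11=C1–OSiMe3 and C10=C9–OSiMe3). One-electron oxidation with (NH4)2Ce(NO3)6 and NaHCO3 in MeCN at −30 °C then couples the two silyl enol ethers through a radical cation, with no free carbonyl, amide base or iodide present. This closes C10–C11 and comes back to the route at 10.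

Step 3 (ring enlargement). The secondary diazoalkane may fail to add to the hindered, conjugated C9 carbonyl, or may add to the C7=C8 alkene instead. The fallback sets out from 4: diazomethane with Sc(OTf)3 inserts an unsubstituted CH2 and gives the C10-unsubstituted ring-enlarged enone F2. C10 is its only enolisable position, so LiN(iPr)2 followed by CH3I introduces the methyl group and comes back to the route at 5.

Step 2 (Diels–Alder). The β-carbon of 3 is neopentyl, so the chiral Lewis acid may give low conversion or low enantioselectivity. The fallback sets out from 2 and 3: the cycloaddition is run without chiral control (toluene, sealed tube, 130–150 °C), which gives 4 as a racemate, that is, together with the mirror-image cis-octalenone F3. Preparative supercritical-fluid chromatography on a chiral stationary phase removes F3 and comes back to the route at 4.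

## Further compounds

F1 | step 6 | bis(trimethylsilyl enol ether) of 7 (C11=C1–OSiMe3 and C10=C9–OSiMe3) | [C@H]12O[C@H]1C(C)(C)[C@@H]3C=C(O[Si](C)(C)C)C=C(C)[C@@H]3C(C)=C2O[Si](C)(C)C
F2 | step 3 | C10-unsubstituted ring-enlarged enone (5 without the C10 methyl group) | C1=CC(C)(C)[C@@H]2CC(O[Si](C)(C)C(C)(C)C)=C[C@H](C)[C@@H]2CC1=O
F3 | step 2 | mirror-image cis-octalenone (enantiomer of 4) | C1=CC(C)(C)[C@H]2CC(O[Si](C)(C)C(C)(C)C)=C[C@@H](C)[C@H]2C1=O
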